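**Plan**

- The furan (O1', C2' carrying the CH2CO2Me arm, C3', C4', C5' carrying the chain) has only hydrogen on C3' and C4'. The C3'–C4' bond is therefore cut back to two vinyl groups on C2' and C5', held together by the ring oxygen, with the aromatic ring masked as a 2-methoxy-2,5-dihydrofuran.
- Further cuts: the C5'–O ketal bond (allylic alcohol plus a 1-alkyl-1-methoxyallene), the C5'–CH2 bond to the chain (lithiated methoxyallene plus a primary iodide), the aldol bond of the hydroxy ester, and the three C–C bonds at the chain stereocentre (boron-to-carbon migration, Zweifel vinylation, hydroformylation).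
- Forward: the chiral chain is built first and ends as an iodide with the aldehyde masked as its dimethyl acetal. It is joined to C5' through methoxyallene, the ester half is added through oxygen, the ring is closed by metathesis, and acid aromatizes the ring and frees the aldehyde.
- Stereochemistry: the single (R) centre comes from (−)-sparteine-mediated lithiation of pentyl N,N-diisopropylcarbamate, stereospecific borylation and 1,2-migration, and a stereoretentive Zweifel vinylation. The two temporary ring centres need no control.

Key step: step 12

Remark: the hydroxy ester is used as the racemate and the mixed ketal is carried as a diastereomer mixture, because both of these centres become sp2 carbons of the furan.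

**Route**

Step 1
Reactants: 1 pentan-1-ol
Product: 2 pentyl N,N-diisopropylcarbamate
Conditions: iPr2NCOCl, Et3N, CH2Cl2, reflux
Reagents that add atoms: N,N-diisopropylcarbamoyl chloride, CC(C)N(C(C)C)C(=O)Cl
Why: Carbamoylation of a primary alcohol with a carbamoyl chloride gives the hindered carbamate that directs and stabilises the later α-lithiation.

Step 2
Reactants: 3 7-bromoheptan-1-ol
Product: 4 [(7-bromoheptyl)oxy](tert-butyl)dimethylsilane
Conditions: TBSCl, imidazole, CH2Cl2, 0 °C → rt
Reagents that add atoms: tert-butyldimethylsilyl chloride, CC(C)(C)[Si](C)(C)Cl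
Why: Silylation of a primary alcohol under imidazole catalysis is fast and leaves the primary bromide untouched.

Step 3
Reactants: 4 [(7-bromoheptyl)oxy](tert-butyl)dimethylsilane
Product: 5 tert-butyldimethyl{[7-(4,4,5,5-tetramethyl-1,3,2-dioxaborolan-2-yl)heptyl]oxy}silane
Conditions: B2pin2, CuI (10 mol%), PPh3 (13 mol%), LiOMe, DMF, rt
Reagents that add atoms: bis(pinacolato)diboron, CC1(C)OB(OC1(C)C)B1OC(C)(C)C(C)(C)O1
Why: Copper-catalysed borylation of an unactivated primary alkyl bromide with B2pin2 proceeds through a copper boryl species at room temperature and tolerates the silyl ether.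

Step 4
Reactants: 2 pentyl N,N-diisopropylcarbamate; 5 tert-butyldimethyl{[7-(4,4,5,5-tetramethyl-1,3,2-dioxaborolan-2-yl)heptyl]oxy}silane
Product: 8 tert-butyldimethyl{[(8R)-8-(4,4,5,5-tetramethyl-1,3,2-dioxaborolan-2-yl)dodecyl]oxy}silane, via (S)-1-lithiopentyl N,N-diisopropylcarbamate 6 (not isolated), via lithium boronate complex 7 (not isolated)
Conditions: 2, (−)-sparteine, s-BuLi, Et2O, −78 °C, 5 h; then 5, −78 °C, 1 h; then MgBr2·OEt2, −78 °C → reflux
Reagents that add atoms: none
Why: Lithiation–borylation, in which s-BuLi/(−)-sparteine removes the pro-S proton to give the configurationally stable (S)-lithio carbamate, the boronic ester is captured with retention, and the heptyl group then migrates from boron to carbon with inversion as the carbamate leaves, which sets the (R) centre.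

Step 5
Reactants: 8 tert-butyldimethyl{[(8R)-8-(4,4,5,5-tetramethyl-1,3,2-dioxaborolan-2-yl)dodecyl]oxy}silane
Product: 11 tert-butyl{[(8R)-8-ethenyldodecyl]oxy}dimethylsilane, via vinyl boronate complex 9 (not isolated), via β-iodoalkyl boronic ester 10 (not isolated)
Conditions: CH2=CHMgBr (4 equiv), THF, rt; then I2, MeOH, −78 °C; then NaOMe, MeOH, −78 °C → rt; Na2S2O3 (aq)
Reagents that add atoms: vinylmagnesium bromide, C=C[Mg]Br
Why: Zweifel olefination, in which iodine activates the vinyl boronate for 1,2-migration of the secondary alkyl group with retention and methoxide then triggers anti elimination of boron and iodine, so the (R) centre is carried over unchanged.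

Step 6
Reactants: 11 tert-butyl{[(8R)-8-ethenyldodecyl]oxy}dimethylsilane
Product: 12 (4R)-4-butyl-11-[(tert-butyldimethylsilyl)oxy]undecanal
Conditions: Rh(acac)(CO)2 (1 mol%), Xantphos (3 mol%), CO/H2 (1:1, 10 bar), toluene, 70 °C
Reagents that add atoms: carbon monoxide, [C-]#[O+]
Why: Rhodium-catalysed hydroformylation with a wide-bite-angle diphosphine places the formyl group on the terminal carbon, the branching next to the alkene reinforcing linear selectivity, and the weakly isomerizing ligand should leave the allylic stereocentre intact.

Step 7
Reactants: 12 (4R)-4-butyl-11-[(tert-butyldimethylsilyl)oxy]undecanal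
Product: 14 (8R)-8-butyl-11,11-dimethoxyundecan-1-ol, via silyl ether dimethyl acetal 13 (not isolated)
Conditions: camphorsulfonic acid (10 mol%), HC(OMe)3 (1.5 equiv), MeOH, rt; then Et3N
Reagents that add atoms: methanol, CO; trimethyl orthoformate, COC(OC)OC
Why: Acid-catalysed acetalization in methanol with orthoformate as water scavenger is fast, and the same acid then methanolyses the primary silyl ether, while the stereocentre lies γ to the carbonyl and cannot enolize.

Step 8
Reactants: 14 (8R)-8-butyl-11,11-dimethoxyundecan-1-ol
Product: 15 (4R)-4-butyl-11-iodo-1,1-dimethoxyundecane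
Conditions: PPh3, I2, imidazole, CH2Cl2, 0 °C → rt
Reagents that add atoms: iodine, II
Why: Appel-type iodination converts the primary alcohol through its alkoxyphosphonium salt into the iodide, and imidazole buffers the medium so that the dimethyl acetal should survive.

Step 9
Reactants: 15 (4R)-4-butyl-11-iodo-1,1-dimethoxyundecane; 16 methoxyallene (1-methoxypropa-1,2-diene)
Product: 18 (11R)-11-butyl-3,14,14-trimethoxytetradeca-1,2-diene, via 1-lithio-1-methoxyallene 17 (not isolated)
Conditions: 16 (2 equiv), n-BuLi, THF, −40 °C; then 15, −78 °C → rt; chromatography on Et3N-deactivated silica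
Reagents that add atoms: none
Why: Methoxyallene is lithiated at the oxygen-bearing carbon and the resulting organolithium is alkylated by the primary iodide in an SN2 reaction at that same carbon, the acetal being inert to organolithium reagents.

Step 10
Reactants: 19 methyl acetate; 20 acrolein
Product: 22 methyl 3-hydroxypent-4-enoate (racemic), via lithium enolate of methyl acetate 21 (not isolated)
Conditions: LiN(iPr)2 (commercial solution), THF, −78 °C; then 20, −78 °C; AcOH quench
Reagents that add atoms: none
Why: Aldol addition of the ester lithium enolate to acrolein at low temperature occurs 1,2 at the carbonyl group, and the cold acidic quench prevents retro-aldol cleavage and dehydration.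

Step 11
Reactants: 18 (11R)-11-butyl-3,14,14-trimethoxytetradeca-1,2-diene; 22 methyl 3-hydroxypent-4-enoate
Product: 23 methyl 3-{[(11R)-11-butyl-3,14,14-trimethoxytetradec-1-en-3-yl]oxy}pent-4-enoate (mixture at the ketal carbon and the carbinol carbon)
Conditions: 22 (1.5 equiv), Pd(OAc)2 (5 mol%), dppp (7.5 mol%), Et3N (1.5 equiv), MeCN, rt → 40 °C; chromatography on Et3N-deactivated silica
Reagents that add atoms: none
Why: Palladium-catalysed hydroalkoxylation of an alkoxyallene, in which a palladium hydride adds to the allene to give a methoxy-substituted π-allyl complex that the alcohol attacks at the oxygen-bearing terminus, gives the O,O-ketal with a terminal vinyl group under basic conditions that preserve both acetals.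

Step 12
Reactants: 23 methyl 3-{[(11R)-11-butyl-3,14,14-trimethoxytetradec-1-en-3-yl]oxy}pent-4-enoate
Product: 24 methyl 2-{5-[(8R)-8-butyl-11,11-dimethoxyundecyl]-5-methoxy-2,5-dihydrofuran-2-yl}acetate (mixture at the two ring centres)
Conditions: (H2IMes)(PCy3)Cl2Ru=CHPh (second-generation Grubbs catalyst, 5 mol%), CH2Cl2 (0.005 M), 40 °C
Reagents that add atoms: none
Why: Ring-closing metathesis: the ruthenium benzylidene exchanges onto the less hindered vinyl group at C2', the new alkylidene adds to the vinyl group on the ketal carbon C5' in a [2+2] step, and cycloreversion of the ruthenacyclobutane releases the ring alkene, ethene being lost on turnover. The closest known reaction type is the ring-closing metathesis of mixed allylic acetals to 2-alkoxy-2,5-dihydrofurans, applied here to the corresponding ketal. The one ring formed, the five-membered oxacycle, closes at carbon by making the C3'=C4' double bond of a 4-oxahepta-1,6-diene unit, a kinetically favoured five-membered closure. No new stereocentre arises; C2' and C5' remain mixtures that aromatization erases, and the remote (R) centre is untouched. The selectivity needed is ring closure over intermolecular cross-metathesis, and it is secured by the two monosubstituted alkenes being held 1,6 to each other by the oxygen bridge and by high dilution, while the ester and the dimethyl acetal are inert to the catalyst.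

Step 13
Reactants: 24 methyl 2-{5-[(8R)-8-butyl-11,11-dimethoxyundecyl]-5-methoxy-2,5-dihydrofuran-2-yl}acetate
Product: 26 methyl 2-{5-[(8R)-8-butyl-11-oxoundecyl]furan-2-yl}acetate, via furan dimethyl acetal 25 (not isolated)
Conditions: 1 M aq. HCl, THF, 0 °C → rt; NaHCO3 (aq)
Reagents that add atoms: water, O
Why: Acid-catalysed elimination, in which ionization of the ring ketal with loss of methanol gives a cyclic oxocarbenium ion that loses the C2' proton to form the aromatic furan without any oxidant, is followed in the same aqueous acid by hydrolysis of the dimethyl acetal to the aldehyde, and the methyl ester should survive dilute acid at room temperature.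

**Compound list**

1 | pentan-1-ol | CCCCCO | starting material
2 | pentyl N,N-diisopropylcarbamate | CCCCCOC(=O)N(C(C)C)C(C)C | intermediate
3 | 7-bromoheptan-1-ol | OCCCCCCCBr | starting material
4 | [(7-bromoheptyl)oxy](tert-butyl)dimethylsilane | CC(C)(C)[Si](C)(C)OCCCCCCCBr | intermediate
5 | tert-butyldimethyl{[7-(4,4,5,5-tetramethyl-1,3,2-dioxaborolan-2-yl)heptyl]oxy}silane | CC(C)(C)[Si](C)(C)OCCCCCCCB1OC(C)(C)C(C)(C)O1 | intermediate
6 | (S)-1-lithiopentyl N,N-diisopropylcarbamate, as its (−)-sparteine complex | CCCC[C@H]([Li])OC(=O)N(C(C)C)C(C)C | intermediate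
7 | lithium boronate complex of 6 with 5, (S) at the carbamate-bearing carbon | CCCC[C@H]([B-]1(CCCCCCCO[Si](C)(C)C(C)(C)C)OC(C)(C)C(C)(C)O1)OC(=O)N(C(C)C)C(C)C.[Li+] | intermediate
8 | tert-butyldimethyl{[(8R)-8-(4,4,5,5-tetramethyl-1,3,2-dioxaborolan-2-yl)dodecyl]oxy}silane | CCCC[C@@H](B1OC(C)(C)C(C)(C)O1)CCCCCCCO[Si](C)(C)C(C)(C)C | intermediate
9 | bromomagnesium vinyl boronate complex of 8, (R) at the boron-bearing carbon | CCCC[C@@H]([B-]1(C=C)OC(C)(C)C(C)(C)O1)CCCCCCCO[Si](C)(C)C(C)(C)C.[Mg+2].[Br-] | intermediate
10 | tert-butyl{[(8R)-8-butyl-10-iodo-9-(4,4,5,5-tetramethyl-1,3,2-dioxaborolan-2-yl)decyl]oxy}dimethylsilane, mixture at C9 | CCCC[C@@H](C(CI)B1OC(C)(C)C(C)(C)O1)CCCCCCCO[Si](C)(C)C(C)(C)C | intermediate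
11 | tert-butyl{[(8R)-8-ethenyldodecyl]oxy}dimethylsilane | CCCC[C@@H](C=C)CCCCCCCO[Si](C)(C)C(C)(C)C | intermediate
12 | (4R)-4-butyl-11-[(tert-butyldimethylsilyl)oxy]undecanal | CCCC[C@@H](CCC=O)CCCCCCCO[Si](C)(C)C(C)(C)C | intermediate
13 | tert-butyl{[(8R)-8-butyl-11,11-dimethoxyundecyl]oxy}dimethylsilane | CCCC[C@@H](CCC(OC)OC)CCCCCCCO[Si](C)(C)C(C)(C)C | intermediate
14 | (8R)-8-butyl-11,11-dimethoxyundecan-1-ol | CCCC[C@@H](CCC(OC)OC)CCCCCCCO | intermediate
15 | (4R)-4-butyl-11-iodo-1,1-dimethoxyundecane | CCCC[C@@H](CCC(OC)OC)CCCCCCCI | intermediate
16 | methoxyallene (1-methoxypropa-1,2-diene) | COC=C=C | starting material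
17 | 1-lithio-1-methoxyallene | COC([Li])=C=C | intermediate
18 | (11R)-11-butyl-3,14,14-trimethoxytetradeca-1,2-diene | CCCC[C@@H](CCC(OC)OC)CCCCCCCC(OC)=C=C | intermediate
19 | methyl acetate | COC(C)=O | starting material
20 | acrolein | C=CC=O | starting material
21 | lithium enolate of methyl acetate | C=C(OC)[O-].[Li+] | intermediate
22 | methyl 3-hydroxypent-4-enoate, racemic | C=CC(O)CC(=O)OC | intermediate
23 | methyl 3-{[(11R)-11-butyl-3,14,14-trimethoxytetradec-1-en-3-yl]oxy}pent-4-enoate, mixture at the ketal and carbinol carbons | CCCC[C@@H](CCC(OC)OC)CCCCCCCC(OC)(C=C)OC(C=C)CC(=O)OC | intermediate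
24 | methyl 2-{5-[(8R)-8-butyl-11,11-dimethoxyundecyl]-5-methoxy-2,5-dihydrofuran-2-yl}acetate, mixture at the two ring centres | CCCC[C@@H](CCC(OC)OC)CCCCCCCC1(OC)C=CC(CC(=O)OC)O1 | intermediate
25 | methyl 2-{5-[(8R)-8-butyl-11,11-dimethoxyundecyl]furan-2-yl}acetate | CCCC[C@@H](CCC(OC)OC)CCCCCCCc1ccc(CC(=O)OC)o1 | intermediate
26 | methyl 2-{5-[(8R)-8-butyl-11-oxoundecyl]furan-2-yl}acetate | CCCC[C@@H](CCC=O)CCCCCCCc1ccc(CC(=O)OC)o1 | target

**Step count**

Total: 13 steps. Longest linear sequence: 11 steps (steps 2 to 9 and 11 to 13, from 7-bromoheptan-1-ol).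

**Steps most likely to fail**

Step 11. Hydropalladation of the 1,1-disubstituted allene may be slow, and the hindered secondary alcohol may attack the distal terminus of the allyl complex, giving an enol ether in place of the ketal. The fallback sets out from allene 18 and hydroxy ester 22 and returns at ketal 23. It makes the C5'–O bond by a different reaction, Brønsted-acid ketalization of the allenyl enol ether, as in mixed-ketal protection with 2-methoxypropene. With pyridinium p-toluenesulfonate (catalytic) and 4 Å sieves in CH2Cl2 at −20 °C, protonation of the central allene carbon should give the vinyl-substituted oxocarbenium ion, which the alcohol captures at the oxygen-bearing carbon. Triethylamine is added before work-up. No new compound arises on this path (F0).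

Step 12. Loading of the catalyst and cyclization at the alkene next to the fully substituted ketal carbon may be slow, so that intermolecular metathesis or acid-promoted ionization of the labile ketal takes over. The fallback sets out from allene 18 and returns at furan acetal 25. It forms the C3'=C4' bond by cross-metathesis and closes the ring at oxygen. Brief hydrolysis of the allenyl ether with catalytic oxalic acid in wet THF at 0 °C should give the vinyl ketone (11R)-11-butyl-14,14-dimethoxytetradec-1-en-3-one F1, the dimethyl acetal being far slower to hydrolyse. Cross-metathesis of F1 with an excess of hydroxy ester 22, using (H2IMes)Cl2Ru=CH(C6H4-2-OiPr) (second-generation Hoveyda–Grubbs catalyst) in CH2Cl2 at 40 °C, should give the γ-hydroxy enone methyl (4E,14R)-14-butyl-3-hydroxy-17,17-dimethoxy-6-oxoheptadec-4-enoate F2. Pyridinium p-toluenesulfonate in CH2Cl2 then isomerizes the alkene, cyclizes the hydroxy ketone and dehydrates it to furan 25, which is taken to 26 under the conditions of step 13.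

Step 6. Reversible rhodium hydride addition may move the double bond toward the allylic stereocentre, eroding enantiomeric purity, and some branched aldehyde may form. The fallback sets out from alkene 11 and returns at hydroxy acetal 14. It builds the arm without any metal hydride that can reach the stereocentre. Hydroboration with 9-BBN in THF and oxidation with NaOH/H2O2 should give (3R)-3-butyl-10-[(tert-butyldimethylsilyl)oxy]decan-1-ol F3. Oxidation with Dess–Martin periodinane buffered with NaHCO3 gives (3R)-3-butyl-10-[(tert-butyldimethylsilyl)oxy]decanal F4, whose stereocentre is β to the carbonyl and so not epimerizable. Wittig reaction with (methoxymethyl)triphenylphosphonium chloride and KN(SiMe3)2 in THF gives the enol ether tert-butyl{[(8R)-8-butyl-11-methoxyundec-10-en-1-yl]oxy}dimethylsilane F5 as an E/Z mixture. Under the conditions of step 7, F5 adds methanol to give the dimethyl acetal and loses the silyl group, giving 14.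

**Further compounds**

F0 | step 11 | none | none
F1 | step 12 | (11R)-11-butyl-14,14-dimethoxytetradec-1-en-3-one | CCCC[C@@H](CCC(OC)OC)CCCCCCCC(=O)C=C
F2 | step 12 | methyl (4E,14R)-14-butyl-3-hydroxy-17,17-dimethoxy-6-oxoheptadec-4-enoate, mixture at C3 | CCCC[C@@H](CCC(OC)OC)CCCCCCCC(=O)/C=C/C(O)CC(=O)OC
F3 | step 6 | (3R)-3-butyl-10-[(tert-butyldimethylsilyl)oxy]decan-1-ol | CCCC[C@@H](CCO)CCCCCCCO[Si](C)(C)C(C)(C)C
F4 | step 6 | (3R)-3-butyl-10-[(tert-butyldimethylsilyl)oxy]decanal | CCCC[C@@H](CC=O)CCCCCCCO[Si](C)(C)C(C)(C)C
F5 | step 6 | tert-butyl{[(8R)-8-butyl-11-methoxyundec-10-en-1-yl]oxy}dimethylsilane, E/Z mixture | CCCC[C@@H](CC=COC)CCCCCCCO[Si](C)(C)C(C)(C)C
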